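**Plan**

- Numbering is that of spiro[5.5]undecane: ring B is C1–C5 (C2 ketone, C3 carbinol carbon with the CH2Cl branch), C6 is the spiro carbon, ring A is C7–C11 (C7 methylidene, C9 OH, C10 Br, C11 gem-dimethyl).
- Retrosynthesis: the chlorohydrin goes back to a C3 spiro-epoxide and this to an α-methylene ketone. Ring B is then cut at C2–C3 and C5–C6 in one operation, to aldehyde 9 (ring A plus C1 and C2) and the four-carbon propargylic boronate 12. Ring A comes from ketoisophorone.
- Enabling feature: the C7 methylidene sits next to the spiro carbon C6 (ene retron, i.e. a C6=C7 alkene with a methyl on C7), and C2/C3 are vicinally oxygenated with a one-carbon branch on C3 (aldehyde allenylation retron). One C4 unit can therefore add to the aldehyde through C3 and then be attacked at C5 by the ring A alkene.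
- Forward order: ring A (steps 1–6), boronate (step 7), ring B in one flask (step 8, C2–C3 then C5–C6), ring B adjustment (steps 9–12).
- Stereochemistry: C9 from the catalyst in step 2 and C10 by dynamic kinetic resolution (cis); C6 in step 8 under control of ring A; C3 in step 11 under control of C6 through the ring B chair.

Key step: step 8

Remark: bromoketone 3 epimerises at C5 (α to the C4 carbonyl), which is what lets step 2 turn the racemate into one stereoisomer; the ligand enantiomer is assigned by analogy and is exchanged if the sense proves opposite. TBS = tert-butyldimethylsilyl, B(pin) = pinacol boronate.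

**Step 1**
Reactants: 1 ketoisophorone (2,6,6-trimethylcyclohex-2-ene-1,4-dione)
Product: 3 5-bromo-2,6,6-trimethylcyclohex-2-ene-1,4-dione (racemic), via lithium dienolate 2 (not isolated)
Conditions: LiN(SiMe3)2, THF, −78 °C; then NBS, −78 → 0 °C; aqueous work-up
Reagents that add atoms: N-bromosuccinimide, O=C1CCC(=O)N1Br
Why: Kinetic deprotonation should occur at C5, the only sp3 α-carbon of the enedione, and the enolate is brominated by NBS (α-bromination of a ketone enolate).

**Step 2**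
Reactants: 3 5-bromo-2,6,6-trimethylcyclohex-2-ene-1,4-dione
Product: 4 (4S,5R)-5-bromo-4-hydroxy-2,6,6-trimethylcyclohex-2-en-1-one
Conditions: RuCl[(R,R)-TsDPEN](p-cymene) (1 mol%), HCO2H/Et3N (5:2), CH2Cl2, 25 °C
Reagents that add atoms: none
Why: Noyori asymmetric transfer hydrogenation with dynamic kinetic resolution: 3 epimerises at C5 under the basic conditions while the ruthenium hydride reduces only the less hindered C4 carbonyl, anti to bromine, so the ligand sets C4 and the cis relation sets C5.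

**Step 3**
Reactants: 4 (4S,5R)-5-bromo-4-hydroxy-2,6,6-trimethylcyclohex-2-en-1-one
Product: 5 (4S,5R)-5-bromo-4-(TBS-oxy)-2,6,6-trimethylcyclohex-2-en-1-one
Conditions: TBSOTf, 2,6-lutidine, CH2Cl2, −78 → 0 °C
Reagents that add atoms: tert-butyldimethylsilyl trifluoromethanesulfonate, CC(C)(C)[Si](C)(C)OS(=O)(=O)C(F)(F)F
Why: O-Silylation of the hindered secondary alcohol with a silyl triflate and a hindered base should proceed without touching either stereocenter.

**Step 4**
Reactants: 5 (4S,5R)-5-bromo-4-(TBS-oxy)-2,6,6-trimethylcyclohex-2-en-1-one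
Product: 7 (4S,5R)-5-bromo-4-(TBS-oxy)-2,6,6-trimethylcyclohex-1-en-1-yl trifluoromethanesulfonate, via lithium enolate 6 (not isolated)
Conditions: LiBH(s-Bu)3, THF, −78 °C; then PhNTf2, −78 → 0 °C
Reagents that add atoms: N-phenylbis(trifluoromethanesulfonimide), O=S(=O)(N(c1ccccc1)S(=O)(=O)C(F)(F)F)C(F)(F)F
Why: Conjugate hydride reduction of the enone, whose carbonyl is shielded by the gem-dimethyl group, gives the enolate regiospecifically, and O-sulfonylation gives the tetrasubstituted enol triflate.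

**Step 5**
Reactants: 7 (4S,5R)-5-bromo-4-(TBS-oxy)-2,6,6-trimethylcyclohex-1-en-1-yl trifluoromethanesulfonate
Product: 8 ethyl 2-[(4S,5R)-5-bromo-4-(TBS-oxy)-2,6,6-trimethylcyclohex-1-en-1-yl]acetate
Conditions: BrZnCH2CO2Et, Pd2(dba)3 (2.5 mol%), XPhos (10 mol%), THF, 60 °C
Reagents that add atoms: (2-ethoxy-2-oxoethyl)zinc bromide, CCOC(=O)C[Zn]Br
Why: Negishi cross-coupling of the enol triflate with the Reformatsky reagent should install the two-carbon arm with the alkene kept in place; the neopentyl-type secondary bromide is inert to the palladium catalyst.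

**Step 6**
Reactants: 8 ethyl 2-[(4S,5R)-5-bromo-4-(TBS-oxy)-2,6,6-trimethylcyclohex-1-en-1-yl]acetate
Product: 9 2-[(4S,5R)-5-bromo-4-(TBS-oxy)-2,6,6-trimethylcyclohex-1-en-1-yl]acetaldehyde
Conditions: i-Bu2AlH (1.05 equiv), CH2Cl2, −78 °C; aq. potassium sodium tartrate
Reagents that add atoms: none
Why: Partial reduction of the ester stops at the aluminium hemiacetal at −78 °C, which should release the β,γ-unsaturated aldehyde on work-up.

**Step 7**
Reactants: 10 tert-butyldimethyl(prop-2-yn-1-yloxy)silane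
Product: 12 tert-butyldimethyl{[4-(4,4,5,5-tetramethyl-1,3,2-dioxaborolan-2-yl)but-2-yn-1-yl]oxy}silane, via lithium acetylide 11 (not isolated)
Conditions: n-BuLi, THF, −78 °C; then ICH2B(pin), −78 → 23 °C
Reagents that add atoms: 2-(iodomethyl)-4,4,5,5-tetramethyl-1,3,2-dioxaborolane, ICB1OC(C)(C)C(C)(C)O1
Why: Matteson homologation: the acetylide forms a boron ate complex whose alkynyl group migrates to the CH2 carbon with loss of iodide, giving the propargylic boronate.

**Step 8**
Reactants: 9 2-[(4S,5R)-5-bromo-4-(TBS-oxy)-2,6,6-trimethylcyclohex-1-en-1-yl]acetaldehyde; 12 tert-butyldimethyl{[4-(4,4,5,5-tetramethyl-1,3,2-dioxaborolan-2-yl)but-2-yn-1-yl]oxy}silane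
Product: 15 (6R,9S,10R)-10-bromo-9-(TBS-oxy)-3-[(TBS-oxy)methyl]-11,11-dimethyl-7-methylidenespiro[5.5]undec-3-en-2-ol (both C2 epimers), via allenyl borate 13 (not isolated), via spirocyclic borate 14 (not isolated)
Conditions: 12 (1.3 equiv), (PhO)2P(O)OH (5 mol%), CH2Cl2, 0 → 23 °C; then Ph3PAuNTf2 (5 mol%), same flask, 23 °C; aq. NaHCO3 work-up
Reagents that add atoms: none
Why: Proposed new method: the γ-substituted propargylic boronate adds to the aldehyde through a closed six-membered SE2′ transition state at its silyloxymethyl-bearing alkyne carbon (C2–C3 bond, allenyl carbinol held as borate 13), and the cationic gold complex then activates the terminal allene C=C so that the tetrasubstituted ring A alkene attacks the allene CH2 through C6 (C5–C6 bond), after which the C7 cation passes a methyl proton to the vinyl-gold carbon C4 and releases the catalyst, a formal Alder-ene reaction that leaves the C7 methylidene. The closest known reaction types are the allenylation of aldehydes by γ-substituted propargylic boronates and the gold-catalysed cycloisomerisation of allenenes to 1,4-dienes; their use in one flask and the attack of a tetrasubstituted alkene on a 1,1-disubstituted allene are not known. Ring B closes in a 6-endo mode at the allene terminus, because the two-atom tether makes attack at the inner allene carbons (four- or five-membered ring) or attack through C7 (seven-membered ring) unfavourable. C6 is set by ring A, the new bond forming on the alkene face opposite the C10 bromine and the C9 silyloxy group, while the C2 carbinol center forms without control and is erased by the oxidation in step 9. The step needs carbon- over oxygen-cyclisation, secured by keeping the C2 oxygen as the weakly nucleophilic borate, and loss of the methyl proton instead of a C8 proton or a 1,2-shift, secured because the methyl group is cis to the tether-bearing carbon on the alkene and so lies next to C4.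

**Step 9**
Reactants: 15 (6R,9S,10R)-10-bromo-9-(TBS-oxy)-3-[(TBS-oxy)methyl]-11,11-dimethyl-7-methylidenespiro[5.5]undec-3-en-2-ol
Product: 16 (6R,9S,10R)-10-bromo-9-(TBS-oxy)-3-[(TBS-oxy)methyl]-11,11-dimethyl-7-methylidenespiro[5.5]undec-3-en-2-one
Conditions: Dess–Martin periodinane, NaHCO3, CH2Cl2, 0 → 23 °C
Reagents that add atoms: none
Why: Dess–Martin oxidation of the allylic alcohol should convert both C2 epimers into one enone.

**Step 10**
Reactants: 16 (6R,9S,10R)-10-bromo-9-(TBS-oxy)-3-[(TBS-oxy)methyl]-11,11-dimethyl-7-methylidenespiro[5.5]undec-3-en-2-one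
Product: 18 (6R,9S,10R)-10-bromo-9-(TBS-oxy)-3-[(TBS-oxy)methyl]-11,11-dimethyl-7-methylidenespiro[5.5]undecan-2-one (C3 epimers), via lithium enolate 17 (not isolated)
Conditions: LiBH(s-Bu)3 (1.05 equiv), THF, −78 °C; then H2O, −78 → 0 °C
Reagents that add atoms: none
Why: Conjugate reduction adds hydride at C4 of the enone only (the methylidene is untouched), the β-silyloxy enolate is stable at −78 °C, and the C3 center formed on protonation is removed again in step 11.

**Step 11**
Reactants: 18 (6R,9S,10R)-10-bromo-9-(TBS-oxy)-3-[(TBS-oxy)methyl]-11,11-dimethyl-7-methylidenespiro[5.5]undecan-2-one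
Product: 20 (3R,6R,9S,10R)-10-bromo-9-(TBS-oxy)-11,11-dimethyl-7-methylidenespiro[5.5]undecan-2-one-3-spiro-2′-oxirane (oxirane oxygen on C3, cis to C11), via methylene ketone 19 (not isolated)
Conditions: H2O2 (30%), NaOH, MeOH, 0 → 23 °C
Reagents that add atoms: hydrogen peroxide, OO
Why: Base-induced β-elimination (E1cB) of silanolate gives the α-methylene ketone, which alone undergoes Weitz–Scheffer nucleophilic epoxidation; the enolate closes the oxirane with the new C3–O bond axial on the ring B chair that keeps C11 equatorial, anti to the axial C7, which sets C3.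

**Step 12**
Reactants: 20 (3R,6R,9S,10R)-10-bromo-9-(TBS-oxy)-11,11-dimethyl-7-methylidenespiro[5.5]undecan-2-one-3-spiro-2′-oxirane
Product: 22 (3S,6R,9S,10R)-10-bromo-3-(chloromethyl)-3,9-dihydroxy-11,11-dimethyl-7-methylidenespiro[5.5]undecan-2-one, via silyl chlorohydrin 21 (not isolated)
Conditions: HCl (3 M aq.), THF, 0 → 23 °C
Reagents that add atoms: hydrogen chloride, Cl
Why: Acid opening of the α,β-epoxy ketone by chloride at the CH2 carbon remote from the carbonyl leaves the C3–O bond and its configuration untouched, and the same acid cleaves the C9 silyl ether.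

**Compound list**

1 | ketoisophorone (2,6,6-trimethylcyclohex-2-ene-1,4-dione) | CC1=CC(=O)CC(C)(C)C1=O | starting material
2 | lithium 3,3,5-trimethyl-4-oxocyclohexa-1,5-dien-1-olate | [Li+].CC1=CC([O-])=CC(C)(C)C1=O | intermediate
3 | 5-bromo-2,6,6-trimethylcyclohex-2-ene-1,4-dione (racemic) | CC1=CC(=O)C(Br)C(C)(C)C1=O | intermediate
4 | (4S,5R)-5-bromo-4-hydroxy-2,6,6-trimethylcyclohex-2-en-1-one | O=C1C(C)=C[C@H](O)[C@H](Br)C1(C)C | intermediate
5 | (4S,5R)-5-bromo-4-(TBS-oxy)-2,6,6-trimethylcyclohex-2-en-1-one | O=C1C(C)=C[C@H](O[Si](C)(C)C(C)(C)C)[C@H](Br)C1(C)C | intermediate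
6 | lithium (4S,5R)-5-bromo-4-(TBS-oxy)-2,6,6-trimethylcyclohex-1-en-1-olate | [Li+].CC=1C[C@H](O[Si](C)(C)C(C)(C)C)[C@H](Br)C(C)(C)C=1[O-] | intermediate
7 | (4S,5R)-5-bromo-4-(TBS-oxy)-2,6,6-trimethylcyclohex-1-en-1-yl trifluoromethanesulfonate | CC=1C[C@H](O[Si](C)(C)C(C)(C)C)[C@H](Br)C(C)(C)C=1OS(=O)(=O)C(F)(F)F | intermediate
8 | ethyl 2-[(4S,5R)-5-bromo-4-(TBS-oxy)-2,6,6-trimethylcyclohex-1-en-1-yl]acetate | CC=1C[C@H](O[Si](C)(C)C(C)(C)C)[C@H](Br)C(C)(C)C=1CC(=O)OCC | intermediate
9 | 2-[(4S,5R)-5-bromo-4-(TBS-oxy)-2,6,6-trimethylcyclohex-1-en-1-yl]acetaldehyde | CC=1C[C@H](O[Si](C)(C)C(C)(C)C)[C@H](Br)C(C)(C)C=1CC=O | intermediate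
10 | tert-butyldimethyl(prop-2-yn-1-yloxy)silane | C#CCO[Si](C)(C)C(C)(C)C | starting material
11 | lithium 3-(TBS-oxy)prop-1-yn-1-ide | [Li+].[C-]#CCO[Si](C)(C)C(C)(C)C | intermediate
12 | tert-butyldimethyl{[4-(4,4,5,5-tetramethyl-1,3,2-dioxaborolan-2-yl)but-2-yn-1-yl]oxy}silane | CC(C)(C)[Si](C)(C)OCC#CCB1OC(C)(C)C(C)(C)O1 | intermediate
13 | 2-{[1-[(4S,5R)-5-bromo-4-(TBS-oxy)-2,6,6-trimethylcyclohex-1-en-1-yl]-3-[(TBS-oxy)methyl]penta-3,4-dien-2-yl]oxy}-4,4,5,5-tetramethyl-1,3,2-dioxaborolane (C2 epimers) | CC=1C[C@H](O[Si](C)(C)C(C)(C)C)[C@H](Br)C(C)(C)C=1CC(OB1OC(C)(C)C(C)(C)O1)C(CO[Si](C)(C)C(C)(C)C)=C=C | intermediate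
14 | 2-{[(6R,9S,10R)-10-bromo-9-(TBS-oxy)-3-[(TBS-oxy)methyl]-11,11-dimethyl-7-methylidenespiro[5.5]undec-3-en-2-yl]oxy}-4,4,5,5-tetramethyl-1,3,2-dioxaborolane (C2 epimers) | C=C1C[C@H](O[Si](C)(C)C(C)(C)C)[C@H](Br)C(C)(C)[C@@]12CC=C(CO[Si](C)(C)C(C)(C)C)C(OB3OC(C)(C)C(C)(C)O3)C2 | intermediate
15 | (6R,9S,10R)-10-bromo-9-(TBS-oxy)-3-[(TBS-oxy)methyl]-11,11-dimethyl-7-methylidenespiro[5.5]undec-3-en-2-ol (C2 epimers) | C=C1C[C@H](O[Si](C)(C)C(C)(C)C)[C@H](Br)C(C)(C)[C@@]12CC=C(CO[Si](C)(C)C(C)(C)C)C(O)C2 | intermediate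
16 | (6R,9S,10R)-10-bromo-9-(TBS-oxy)-3-[(TBS-oxy)methyl]-11,11-dimethyl-7-methylidenespiro[5.5]undec-3-en-2-one | C=C1C[C@H](O[Si](C)(C)C(C)(C)C)[C@H](Br)C(C)(C)[C@@]12CC=C(CO[Si](C)(C)C(C)(C)C)C(=O)C2 | intermediate
17 | lithium (6R,9S,10R)-10-bromo-9-(TBS-oxy)-3-[(TBS-oxy)methyl]-11,11-dimethyl-7-methylidenespiro[5.5]undec-2-en-2-olate | [Li+].C=C1C[C@H](O[Si](C)(C)C(C)(C)C)[C@H](Br)C(C)(C)[C@@]12CCC(CO[Si](C)(C)C(C)(C)C)=C([O-])C2 | intermediate
18 | (6R,9S,10R)-10-bromo-9-(TBS-oxy)-3-[(TBS-oxy)methyl]-11,11-dimethyl-7-methylidenespiro[5.5]undecan-2-one (C3 epimers) | C=C1C[C@H](O[Si](C)(C)C(C)(C)C)[C@H](Br)C(C)(C)[C@@]12CCC(CO[Si](C)(C)C(C)(C)C)C(=O)C2 | intermediate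
19 | (6R,9S,10R)-10-bromo-9-(TBS-oxy)-11,11-dimethyl-3,7-dimethylidenespiro[5.5]undecan-2-one | C=C1C[C@H](O[Si](C)(C)C(C)(C)C)[C@H](Br)C(C)(C)[C@@]12CCC(=C)C(=O)C2 | intermediate
20 | (3R,6R,9S,10R)-10-bromo-9-(TBS-oxy)-11,11-dimethyl-7-methylidenespiro[5.5]undecan-2-one-3-spiro-2′-oxirane | C=C1C[C@H](O[Si](C)(C)C(C)(C)C)[C@H](Br)C(C)(C)[C@@]12CC[C@@]3(CO3)C(=O)C2 | intermediate
21 | (3S,6R,9S,10R)-10-bromo-9-(TBS-oxy)-3-(chloromethyl)-3-hydroxy-11,11-dimethyl-7-methylidenespiro[5.5]undecan-2-one | C=C1C[C@H](O[Si](C)(C)C(C)(C)C)[C@H](Br)C(C)(C)[C@@]12CC[C@@](O)(CCl)C(=O)C2 | intermediate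
22 | (3S,6R,9S,10R)-10-bromo-3-(chloromethyl)-3,9-dihydroxy-11,11-dimethyl-7-methylidenespiro[5.5]undecan-2-one | C=C1C[C@H](O)[C@H](Br)C(C)(C)[C@@]12CC[C@@](O)(CCl)C(=O)C2 | target

**Count and risks**

Total step count: 12. Longest linear sequence: 11 (steps 1–6 and 8–12; step 7 is the side branch).

Steps most likely to fail:

1. Step 8 (proposed new method). The annulation may fail through cyclisation on oxygen to a dihydrofuran, through loss of a C8 proton or a 1,2-shift at the C7 cation, or through attack on the wrong alkene face. The fallback closes ring B by a Lewis-acid ene reaction of an enone, a known reaction type, and adds the C3 branch afterwards. Setting out from aldehyde 9, 1-lithio-1-methoxyallene (methoxyallene, n-BuLi, THF, −78 °C) is added and the alkoxide is silylated with Et3SiCl to give the silylated methoxyallenyl carbinol F1. Mild acid hydrolysis of the enol ether (0.5 M H2SO4, THF, 0 °C) should give the vinyl ketone F2. Me2AlCl (CH2Cl2, −78 → 0 °C) should promote the intramolecular ene reaction to the spiro ketone F3, with the hydrogen taken from the methyl group cis to the tether. Dimethylsulfoxonium methylide (Me3S(O)I, NaH, DMSO) delivers CH2 equatorially to give the spiro-epoxide F4. Bu4NF/AcOH at 0 °C removes only the triethylsilyl group to give the epoxy alcohol F5, and Dess–Martin oxidation returns to the route at epoxy ketone 20.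

2. Step 2. Epimerisation of 3 may be slower than reduction, or the C–Br bond may be reduced. The fallback replaces asymmetric catalysis by resolution. Setting out from 3, Luche reduction (NaBH4, CeCl3·7H2O, MeOH, −78 °C) should give the racemic cis-bromohydrin F6. Acetylation of its (4R,5S)-enantiomer with Candida antarctica lipase B and vinyl acetate to the acetate F7 should leave the (4S,5R)-alcohol, which is separated by chromatography; the route is rejoined at 4.

3. Step 11. The β-elimination of silanolate may be sluggish, the α-methylene ketone may dimerise, or the oxirane may close on the wrong face. The fallback sets C3 by enolate hydroxylation. Setting out from enone 16, conjugate reduction with LiBH(s-Bu)3 (THF, −78 °C) and oxidation of enolate 17 in the same flask with 2-(phenylsulfonyl)-3-phenyloxaziridine should give the tertiary α-hydroxy ketone F8, oxygen entering axially and anti to C7. HF·pyridine removes both silyl groups to give the triol F9. Mitsunobu cyclodehydration (PPh3, DIAD, THF) of the primary–tertiary diol should give the epoxy ketone F10, and aq. HCl opens it at the CH2 carbon; the route is rejoined at target 22.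

**Further compounds**

F1 | step 8 | {[1-[(4S,5R)-5-bromo-4-(TBS-oxy)-2,6,6-trimethylcyclohex-1-en-1-yl]-3-methoxypenta-3,4-dien-2-yl]oxy}triethylsilane (C2 epimers) | CC=1C[C@H](O[Si](C)(C)C(C)(C)C)[C@H](Br)C(C)(C)C=1CC(O[Si](CC)(CC)CC)C(OC)=C=C
F2 | step 8 | 5-[(4S,5R)-5-bromo-4-(TBS-oxy)-2,6,6-trimethylcyclohex-1-en-1-yl]-4-(triethylsilyloxy)pent-1-en-3-one (C4 epimers) | CC=1C[C@H](O[Si](C)(C)C(C)(C)C)[C@H](Br)C(C)(C)C=1CC(O[Si](CC)(CC)CC)C(=O)C=C
F3 | step 8 | (6R,9S,10R)-10-bromo-9-(TBS-oxy)-11,11-dimethyl-7-methylidene-2-(triethylsilyloxy)spiro[5.5]undecan-3-one (C2 epimers) | C=C1C[C@H](O[Si](C)(C)C(C)(C)C)[C@H](Br)C(C)(C)[C@@]12CCC(=O)C(O[Si](CC)(CC)CC)C2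
F4 | step 8 | (3R,6R,9S,10R)-10-bromo-9-(TBS-oxy)-11,11-dimethyl-7-methylidene-2-(triethylsilyloxy)spiro[5.5]undecane-3-spiro-2′-oxirane (C2 epimers) | C=C1C[C@H](O[Si](C)(C)C(C)(C)C)[C@H](Br)C(C)(C)[C@@]12CC[C@@]3(CO3)C(O[Si](CC)(CC)CC)C2
F5 | step 8 | (3R,6R,9S,10R)-10-bromo-9-(TBS-oxy)-11,11-dimethyl-7-methylidenespiro[5.5]undecan-2-ol-3-spiro-2′-oxirane (C2 epimers) | C=C1C[C@H](O[Si](C)(C)C(C)(C)C)[C@H](Br)C(C)(C)[C@@]12CC[C@@]3(CO3)C(O)C2
F6 | step 2 | (±)-cis-5-bromo-4-hydroxy-2,6,6-trimethylcyclohex-2-en-1-one (both enantiomers) | O=C1C(C)=C[C@H](O)[C@H](Br)C1(C)C.O=C1C(C)=C[C@@H](O)[C@@H](Br)C1(C)C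
F7 | step 2 | (1R,6S)-6-bromo-3,5,5-trimethyl-4-oxocyclohex-2-en-1-yl acetate | O=C1C(C)=C[C@@H](OC(C)=O)[C@@H](Br)C1(C)C
F8 | step 11 | (3R,6R,9S,10R)-10-bromo-9-(TBS-oxy)-3-hydroxy-3-[(TBS-oxy)methyl]-11,11-dimethyl-7-methylidenespiro[5.5]undecan-2-one | C=C1C[C@H](O[Si](C)(C)C(C)(C)C)[C@H](Br)C(C)(C)[C@@]12CC[C@@](O)(CO[Si](C)(C)C(C)(C)C)C(=O)C2
F9 | step 11 | (3R,6R,9S,10R)-10-bromo-3,9-dihydroxy-3-(hydroxymethyl)-11,11-dimethyl-7-methylidenespiro[5.5]undecan-2-one | C=C1C[C@H](O)[C@H](Br)C(C)(C)[C@@]12CC[C@@](O)(CO)C(=O)C2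
F10 | step 11 | (3R,6R,9S,10R)-10-bromo-9-hydroxy-11,11-dimethyl-7-methylidenespiro[5.5]undecan-2-one-3-spiro-2′-oxirane | C=C1C[C@H](O)[C@H](Br)C(C)(C)[C@@]12CC[C@@]3(CO3)C(=O)C2
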